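The numbers of this flask were set for the occasion.

Fast feed or slow?

    starting material + partner + free catalyst → product + free catalyst, rate k1*[starting material]*[partner]*[free catalyst]/(1 + ([starting material]/sat1)) (sat1 = 17 mM, k1 = 31 M⁻² min⁻¹, Ea1 = 43.0 kJ mol⁻¹)
    partner + protic impurity → quenched reagent (k2 = 0.21 M⁻¹ min⁻¹, Ea2 = 83.0 kJ mol⁻¹)
    2 free catalyst → spent catalyst (k3 = 1.4 M⁻¹ min⁻¹, Ea3 = 72.0 kJ mol⁻¹)
    (constants at 60 °C)

common to all: protic impurity 2.50 mM; free catalyst 0.25 mM; time 25 h
- violet: starting material 0.050 M; partner 0.100 M (fed, over 20 h); temperature 60 °C; all else is in the flask from the start; the feed brings no volume worth counting
- teal: starting material 0.050 M (in portions, 2, over 20 h); partner 0.100 M; temperature 60 °C; first portion at the start, last at 20 h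
- blue: starting material 0.050 M (fed, over 20 h); partner 0.100 M; the addition at 40 °C, then warmed to 60 °C; the feed brings no volume worth counting
- red: starting material 0.050 M; partner 0.100 M; everything together at the start at 40 °C, warmed to 60 °C at 20 h
- grey: starting material 0.050 M (fed, over 5.0 h); partner 0.100 M; temperature 60 °C; all else is in the flask from the start; the feed brings no volume worth counting
- amber: starting material 0.050 M (fed, over 20 h); partner 0.100 M; temperature 60 °C; all else is in the flask from the start; the feed brings no volume worth counting

- two of one species on the left: rate k times its square, two consumed each time
- at 60 °C the constants are as listed, elsewhere as the activation energies make them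

- the flask with the highest amount of product, in percent of the starting material charged ("all alike" if they lie within 1.5 percentage points) (violet / teal / blue / red / grey / amber / all alike)
- final product, as a percentage of the starting material charged, in violet
- final product, as a percentage of the starting material charged, in teal
- final product, as a percentage of the starting material charged, in blue
- final product, as a percentage of the starting material charged, in red
- final product, as a percentage of the starting material charged, in grey
- final product, as a percentage of the starting material charged, in amber

**The choice.** For the next warm run, with partner in the flask from the start, we must decide whether to feed the starting material over 5.0 h, as in grey, or over 20 h, as in amber. Both flasks get the same catalyst, so we reckon what that catalyst can deliver and then what each feed costs.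

**The ceiling.** The free catalyst pairs off with a first half-life of 23.8 h, which is of the order of the 25 h run. Its area over time is therefore its charge, times that half-life, times the logarithm of one plus 1.05, the run time in half-lives. With partner in excess, the protic impurity has a pseudo-first-order half-life near 33.0 min, much shorter than the run, so we count 0.0975 M of partner from the start. Multiplying the area by that partner and by the constant of the making gives a dose of 0.775. The ratio c(starting material)/sat is 2.94 at full charge, and dividing the dose by one plus that ratio gives the ceiling, the fraction of the charge converted if starting material stood at its full charge and partner at the figure just counted throughout: 19.7%.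

**The feed.** If c(starting material) rises evenly to its full charge during a steady feed, the saturation term c/(c + sat) averages 0.534 instead of 0.746, so we count the catalyst area spent in that time at 0.715 of its value. The feed over 5.0 h uses 26.6% of the area and the feed over 20 h uses 84.9%. We thus reckon 18.2% for grey and 14.9% for amber. Neither figure subtracts any starting material or partner consumed, so we read both as estimates on the high side. We would charge the next run like grey.

**The forecast.** The forecast names grey and gives 9.9% for violet, 14.9% for teal, 9.8% for blue, 12% for red, 17.1% for grey and 13.3% for amber, on the ground that “Conversion is limited by saturation and catalyst lifetime”. Its figures for grey and amber lie below our estimates.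

**The result.** The flask with most product is grey, with 9.91% in violet, 14.8% in teal, 9.73% in blue, 11.9% in red, 16.9% in grey and 13.2% in amber.

**Partner's draw.** In blue at 18.4 h, the making draws partner 11 times as fast as the quench, with half-lives of 16 d against 170 d, while grey stands at 85.8% of the ceiling and amber at 67.0%. Our dose is proportional to the partner counted after the quench, a factor of 1.72 for the neighbour of blue charged with 0.17 M, all else held, and that neighbour gives 16.5% against blue's 9.73%, a factor of 1.70.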